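The numbers in the tables are calculated for substances that don't exist.

South, east, north and north-east are all read at 12 h, and what that reading shows depends on how far the target has drained into its isomer by then.

| setting | zeta | epsilon | alpha | south | east | north | north-east |
|---|---|---|---|---|---|---|---|
| starting material | 0.10 M | 0.10 M | 0.15 M | 0.10 M | 0.10 M | 0.10 M | 0.10 M |
| target | 1 mM | 1 mM | 1 mM | 1.00 mM | 1.00 mM | 1.00 mM | 1.00 mM |
| protic impurity | 0.025 M | 0.038 M | 0.050 M | 0.0500 M | 0.0500 M | 0.0500 M | 0.0500 M |
| temperature | 12 °C | 29 °C | 12 °C | 20 °C | 35 °C | 5 °C |  |
| remark | run made earlier | run made earlier | run made earlier |  |  |  | at 35 °C until 2.5 h, from then on at 5 °C |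
| time |  |  |  | 12 h | 12 h | 12 h | 12 h |

- zeta (time / h: target / %, isomer of the product / %): 0.500: 98, 2; 1.33: 96, 2; 2.50: 96, 4; 4.00: 92, 8; 6.00: 91, 10; 8.00: 92, 8; 10.0: 86, 16
- epsilon (time / h: target / %, isomer of the product / %): 0.500: 91, 9; 0.833: 84, 16; 1.33: 78, 22; 1.50: 75, 25; 2.50: 60, 40; 4.00: 45, 53; 6.00: 31, 69
- alpha (time / h: target / %, isomer of the product / %): 2.00: 96, 5; 4.00: 95, 6; 6.00: 89, 9; 8.00: 88, 11; 10.0: 86, 16

(readings scatter by 2 percentage points)

- which flask leads in share of target in all that became target or isomer of the product ("all alike" within 1.5 percentage points) (south / east / north / north-east / all alike)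
- share of target in all that became target or isomer of the product, south
- share of target in all that became target or isomer of the product, east
- share of target in all that became target or isomer of the product, north
- share of target in all that became target or isomer of the product, north-east

- the earlier runs were read with a standard deviation of 2 percentage points

I take time first. At 0.500 h in the zeta run nearly all of the charge already reads as target, so the starting material goes early; afterwards target turns into isomer, a case of kinetic against thermodynamic control. By hand I treat this as a first-order drain: the share of target in target plus isomer falls exponentially with time, at a drain constant k. Zeta's last reading, 86% target and 16% isomer at 10.0 h, gives 0.0171 /h.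

The charges come next. If they fed the drain, alpha should differ from zeta, for it holds twice the impurity and 0.15 M of starting material. Yet at the same 12 °C it reads 86% and 16% at 10.0 h, the pair zeta gave. I give the charges no term, knowing that two changes can cancel.

Temperature remains. Epsilon's last reading at 29 °C gives 0.195 /h, but epsilon also holds 0.038 M of impurity against 0.025 M in zeta, a difference I pass over because I gave the charges no term. Dividing this by zeta's constant makes time drop out and leaves the speed ratio, the drain constant of the warm run over that of the cold run: 11.4, a reading with the scatter of its readings. Spread as a constant factor per degree, it gives 0.00625 /h at 5 °C, 0.0537 /h at 20 °C and 0.461 /h at 35 °C. My shares are therefore 92.8% for north, 52.5% for south and 0.394% for east. Between the two temperatures of north-east the same rule gives a ratio of 73.8, so I count its cold hours by that factor and reckon 29.7%. In my reckoning north stands highest.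

The forecast also names north, with south 43%, east 0.2%, north 91% and north-east 25%. It says “the impurity order is confounded”. We part most on south, where it estimates 0.07 per hour against my 0.0537 /h.

The flasks give south 52.1%, east 2.10%, north 94.0% and north-east 31.1%, so north leads, and south stands 9.1 points above the forecast.

    starting material → target (k = 3.03 × 10⁻⁴ /min, Ea = 106 kJ/mol)
    target ⇌ isomer of the product (K = 57.0, k = 0.00762 /min, Ea = 106 kJ/mol, ΔH = 0 kJ/mol)
    starting material + target → 2 target (k = 44.5 /M/min, Ea = 56.0 kJ/mol)
    starting material + protic impurity → quenched substrate (k = 0.438 /M/min, Ea = 73.0 kJ/mol)
    (constants at 35 °C)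

By the ratio, the 9.50 h cold stretch of north-east counts as 0.129 h of hot time, and its target goes from 32.3% at 2.50 h to 30.8% at 12.0 h. East at 12 h reads 2.10%, above my 0.394%. The neighbouring flask is east read earlier, with time the one setting changed. At 3.0 h the same hot constant gives a share of 25.1%, and that flask reads a share of 26.3%.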